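The indane is cut at two bonds, C3–C3a (ring F) and C8–ring C. The adjacent stereocentres C3 and C8 hold these aryl groups anti across what was an (E)-C3=C8 alkene, and the C8 hydroxyl occupies the position that boron takes in such an addition. A ring-closing palladium-catalysed conjunctive coupling of an alkenylboron ate complex with the ring F triflate therefore makes both C–C bonds, the five-membered ring and both stereocentres in one operation. Its precursor is a C1/C2 diaryl chain carrying the ring F triflate and an (E)-alkenyl pinacol boronate, with every phenol as a benzyl ether, so that the acid-sensitive C8 carbinol is finally unmasked by neutral hydrogenolysis.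

Key step: step 13

Assumption: the isothiocineole antipode that turns benzaldehyde into (S,S)-stilbene oxide by benzylidene transfer is the one needed in steps 5 and 6 and is taken to be the (1S,4S,5S)-sulfide; if this sense is the other way round, the mirror-image sulfide is used and nothing else changes. The enantiomer of MandyPhos in step 13 is chosen so that it is matched to the substrate.

Labels: indane atoms C1 (bears ring A), C2 (bears the dihydrobenzofuran), C3 (bears C8), C3a and C7a (ring F), C8 (carbinol carbon, bears ring C); ring D is the 3,5-dioxygenated aryl and ring E the 4-oxygenated aryl on the dihydrobenzofuran; Bn = benzyl, Bpin = 4,4,5,5-tetramethyl-1,3,2-dioxaborolan-2-yl; DHBF = the (2R,3R)-6-(benzyloxy)-3-[3,5-bis(benzyloxy)phenyl]-2-[4-(benzyloxy)phenyl]-2,3-dihydro-1-benzofuran-4-yl group.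

Step 1
Reactants: 1 1,3-bis(benzyloxy)-5-bromobenzene
Product: 2 2,4-bis(benzyloxy)-6-bromobenzaldehyde
Conditions: POCl3, DMF, 80 °C; then aq NaOAc
Reagents that add atoms: N,N-dimethylformamide CN(C)C=O; water O
Why: Vilsmeier–Haack formylation of an electron-rich arene, in which the chloroiminium ion attacks the position ortho to bromine and para to a benzyloxy group because the only other activated site lies between two benzyloxy groups and is more crowded.

Step 2
Reactants: 2 2,4-bis(benzyloxy)-6-bromobenzaldehyde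
Product: 3 4-(benzyloxy)-2-bromo-6-hydroxybenzaldehyde
Conditions: MgBr2·OEt2, toluene/Et2O, 80 °C; aq HCl
Reagents that add atoms: none
Why: Chelation-assisted ether cleavage by a magnesium halide, in which magnesium bridges the aldehyde oxygen and the neighbouring ether oxygen so that bromide removes only the ortho benzyl group and the para benzyl ether is kept.

Step 3
Reactants: 3 4-(benzyloxy)-2-bromo-6-hydroxybenzaldehyde; 1 1,3-bis(benzyloxy)-5-bromobenzene
Product: 5 5-(benzyloxy)-2-{[3,5-bis(benzyloxy)phenyl](hydroxy)methyl}-3-bromophenol (racemic), via aryl Grignard reagent 4 (not isolated)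
Conditions: 1 (2.3 equiv), Mg, THF, 50 °C; then 3, 0 °C → rt; aq NH4Cl
Reagents that add atoms: none
Why: Grignard 1,2-addition to the aldehyde after the first equivalent of 4 has deprotonated the phenol; the benzhydrol centre is made racemic on purpose because it becomes trigonal again in ortho-quinone methide 10.

Step 4
Reactants: 5 5-(benzyloxy)-2-{[3,5-bis(benzyloxy)phenyl](hydroxy)methyl}-3-bromophenol
Product: 6 5-(benzyloxy)-2-{[3,5-bis(benzyloxy)phenyl](4-methylbenzenesulfonyl)methyl}-3-bromophenol (racemic)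
Conditions: p-TolSO2Na, HCO2H, THF/H2O, rt
Reagents that add atoms: sodium 4-methylbenzenesulfinate Cc1ccc(cc1)S(=O)[O-].[Na+]
Why: Acid-promoted SN1-type substitution of the electron-rich ortho-hydroxybenzhydrol by the sulfur atom of the sulfinate, giving the sulfone from which mild base can later expel sulfinate; the centre remains racemic.

Step 5
Reactants: 7 (1S,4S,5S)-isothiocineole; 8 4-(benzyloxy)benzyl bromide
Product: 9 (1S,4S,5S)-6-[4-(benzyloxy)benzyl]-4,7,7-trimethyl-6-thiabicyclo[3.2.1]octan-6-ium tetrafluoroborate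
Conditions: NaBF4, CH2Cl2/H2O, rt
Reagents that add atoms: sodium tetrafluoroborate [Na+].F[B-](F)(F)F
Why: SN2 S-alkylation of the sulfide by the benzylic bromide on its less hindered lone pair, driven to completion by exchange of bromide for the non-nucleophilic tetrafluoroborate, so that one sulfonium diastereomer is expected.

Step 6
Reactants: 6 5-(benzyloxy)-2-{[3,5-bis(benzyloxy)phenyl](4-methylbenzenesulfonyl)methyl}-3-bromophenol; 9 the sulfonium tetrafluoroborate
Product: 12 (2R,3R)-6-(benzyloxy)-3-[3,5-bis(benzyloxy)phenyl]-2-[4-(benzyloxy)phenyl]-4-bromo-2,3-dihydro-1-benzofuran (trans), via ortho-quinone methide 10 (not isolated), via sulfonium ylide 11 (not isolated)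
Conditions: Cs2CO3, MeCN/CH2Cl2, −20 °C → rt
Reagents that add atoms: none
Why: Formal [4+1] annulation of a sulfur ylide with an ortho-quinone methide (conjugate addition, then intramolecular SN2 closure by the phenoxide with inversion): carbonate sets free 10 by loss of sulfinate and 11 by deprotonation, the bicyclic sulfide shields one face of the ylide carbon and so fixes C2 of the dihydrobenzofuran, and the anti betaine that keeps the two aryl groups apart places C3 trans to it.

Step 7
Reactants: 13 5,7-dihydroxycoumarin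
Product: 14 5,7-bis(benzyloxy)coumarin
Conditions: BnBr, K2CO3, DMF, 60 °C
Reagents that add atoms: benzyl bromide BrCc1ccccc1
Why: Williamson ether synthesis on both phenols of the coumarin with benzyl bromide and carbonate; no stereocentre is formed.

Step 8
Reactants: 14 5,7-bis(benzyloxy)coumarin; 15 4-(benzyloxy)phenylboronic acid
Product: 16 (4S)-5,7-bis(benzyloxy)-4-[4-(benzyloxy)phenyl]-3,4-dihydro-2H-chromen-2-one
Conditions: Rh(acac)(C2H4)2 (3 mol%), (S)-SEGPHOS, dioxane/H2O 10:1, 60 °C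
Reagents that add atoms: none
Why: Rhodium-catalysed asymmetric 1,4-addition of an arylboronic acid to a coumarin, in which the aryl–rhodium species adds to C4 on the face selected by the bisphosphine and water then releases the lactone; (S)-SEGPHOS is expected to give the 4S centre, the mirror image of the sense that the (R)-ligand shows with coumarin itself.

Step 9
Reactants: 16 (4S)-5,7-bis(benzyloxy)-4-[4-(benzyloxy)phenyl]-3,4-dihydro-2H-chromen-2-one; 12 the (2R,3R)-4-bromodihydrobenzofuran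
Product: 19 (3S,4S)-5,7-bis(benzyloxy)-4-[4-(benzyloxy)phenyl]-3-DHBF-3,4-dihydro-2H-chromen-2-one (trans), via lithium enolate 17 (not isolated), via zinc enolate 18 (not isolated)
Conditions: LiN(SiMe3)2, THF, −78 °C; ZnCl2, −78 °C → rt; 12, Pd(dba)2 (5 mol%), P(t-Bu)3, 60 °C; then DBU (0.2 equiv), CH2Cl2, rt
Reagents that add atoms: none
Why: Palladium-catalysed α-arylation of a Reformatsky-type zinc lactone enolate with an aryl bromide, run in a neutral medium that spares the dihydrobenzofuran and with a bulky electron-rich phosphine for the ortho-substituted bromide; DBU then equilibrates the acidic α-aryl centre C3 to the more stable trans-3,4-diaryl lactone while the non-acidic C4 centre is not touched.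

Step 10
Reactants: 19 the trans-3,4-diaryl lactone
Product: 20 (3S,4S)-5,7-bis(benzyloxy)-4-[4-(benzyloxy)phenyl]-3-DHBF-3,4-dihydro-2H-chromen-2-ol (anomer mixture)
Conditions: i-Bu2AlH, CH2Cl2, −78 °C; aq potassium sodium tartrate
Reagents that add atoms: none
Why: Half-reduction of the lactone to the lactol with i-Bu2AlH at −78 °C, where the aluminium hemiacetal persists until work-up; the anomeric centre forms as a mixture, which does not matter because that carbon becomes the alkene carbon C3.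

Step 11
Reactants: 20 the lactol; 21 bis(4,4,5,5-tetramethyl-1,3,2-dioxaborolan-2-yl)methane
Product: 24 3,5-bis(benzyloxy)-2-{(1S,2S,3E)-1-[4-(benzyloxy)phenyl]-2-DHBF-4-Bpin-but-3-en-1-yl}phenol, via lithiated diborylmethane 22 (not isolated), via open-chain phenoxide aldehyde 23 (not isolated)
Conditions: 21 (2.4 equiv), lithium 2,2,6,6-tetramethylpiperidide (from the amine and n-BuLi), THF, 0 °C; then 20, −78 °C → rt; aq NH4Cl
Reagents that add atoms: none
Why: Boron–Wittig olefination, in which the lactolate opens to aldehyde 23, the α-boryl carbanion 22 adds at low temperature and syn elimination of a borate gives the (E)-alkenyl boronate, while fast addition at −78 °C keeps the enolisable C2 centre from epimerising.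

Step 12
Reactants: 24 the phenol (E)-alkenyl boronate
Product: 25 3,5-bis(benzyloxy)-2-{(1S,2S,3E)-1-[4-(benzyloxy)phenyl]-2-DHBF-4-Bpin-but-3-en-1-yl}phenyl trifluoromethanesulfonate
Conditions: PhNTf2, Et3N, DMAP (10 mol%), CH2Cl2, rt
Reagents that add atoms: N-phenylbis(trifluoromethanesulfonimide) O=S(=O)(N(c1ccccc1)S(=O)(=O)C(F)(F)F)C(F)(F)F
Why: Triflation of the freed phenol with the mild reagent PhNTf2, which does not touch the alkenyl boronate or the benzyl ethers and forms no stereocentre.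

Step 13
Reactants: 25 the (E)-alkenyl boronate triflate; 26 [4-(benzyloxy)phenyl]magnesium bromide
Product: 28 all-trans indane carrying Bpin on C8 and eight aryl benzyl ethers in all (C1 S, C2 S, C3 S, C8 S; boron stands where the C8 oxygen of the target stands), via boron ate complex 27 (not isolated)
Conditions: 26 (1.1 equiv), THF, 0 °C → rt; then NaOTf, Pd(OAc)2 (5 mol%), the matched enantiomer of MandyPhos [1,1′-bis(diphenylphosphino)-2,2′-bis(α-dimethylaminobenzyl)ferrocene] (6 mol%), THF/DMSO, 60 °C, 0.01 M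
Reagents that add atoms: none
Why: Proposed new method: the Grignard reagent adds to boron to give ate complex 27, zerovalent palladium formed from Pd(OAc)2 and the bisphosphine inserts into the ring F carbon–triflate bond, and the cationic arylpalladium binds the tethered C3=C8 alkene and triggers a 1,2-metallate shift in which the 4-(benzyloxy)phenyl group moves from boron to C8 anti to palladium while palladium bonds to C3, after which reductive elimination forms C3–C3a. The closest known reaction is the intermolecular palladium-catalysed conjunctive cross-coupling of alkenylboron ate complexes with aryl triflates, which has not been run in ring-closing form. The indane ring closes in the 5-exo-trig mode with respect to the alkene, through a six-membered palladacycle, and a six-membered carbocycle cannot form because the migrating group can only go to the boron-bearing carbon C8. C8 is set relative to C3 by the stereospecific anti addition across the (E)-alkene, and C3 is set relative to C2 by the cyclisation transition state that keeps the C2 aryl group and the C8 substituent pseudo-equatorial and trans, a preference that the matched ligand antipode reinforces. The step needs the metallate shift to outrun transfer of a group from boron to palladium: intramolecular alkenyl transfer would require an (E)-alkene inside a six-membered ring and is geometrically excluded, the triflate together with NaOTf and DMSO keeps palladium cationic and halide-free, and high dilution holds back intermolecular coupling. Oxidative addition at C3a is used because this carbon is meta to both ring F oxygens and cannot close the ring as a Friedel–Crafts nucleophile.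

Step 14
Reactants: 28 the C8 boronate
Product: 29 octabenzyl ether of the target (C1 S, C2 R, C3 S, C8 S; free C8 carbinol)
Conditions: NaBO3·4H2O, THF/H2O, rt
Reagents that add atoms: sodium perborate tetrahydrate (NaBO3·4H2O, the peroxoborate dimer) [Na+].[Na+].O[B-]1(O)OO[B-](O)(O)OO1
Why: Oxidation of a secondary alkyl boronate with perborate, in which the peroxide adduct rearranges by 1,2-shift of C8 from boron to oxygen with retention, so that the carbinol takes over the C8 configuration made in step 13.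

Step 15
Reactants: 29 the octabenzyl ether
Product: 30 CNP0175860.1, (1S,2R,3S)-1-(4-hydroxyphenyl)-3-[(S)-hydroxy(4-hydroxyphenyl)methyl]-2-[(2R,3R)-3-(3,5-dihydroxyphenyl)-6-hydroxy-2-(4-hydroxyphenyl)-2,3-dihydro-1-benzofuran-4-yl]indane-5,7-diol
Conditions: H2 (1 atm), 10% Pd/C, THF/MeOH, rt
Reagents that add atoms: none
Why: Catalytic hydrogenolysis of the eight aryl benzyl ethers over palladium on carbon, a neutral reaction in which these ethers cleave faster than the benzylic C8–OH bond and the C2–O bond of the dihydrobenzofuran, so that the acid-sensitive 4-hydroxybenzylic carbinol and all six stereocentres are left as they are.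

Compound list
1 | 1,3-bis(benzyloxy)-5-bromobenzene | Brc1cc(OCc2ccccc2)cc(OCc2ccccc2)c1 | starting material
2 | 2,4-bis(benzyloxy)-6-bromobenzaldehyde | O=Cc1c(Br)cc(OCc2ccccc2)cc1OCc1ccccc1 | intermediate
3 | 4-(benzyloxy)-2-bromo-6-hydroxybenzaldehyde | O=Cc1c(Br)cc(OCc2ccccc2)cc1O | intermediate
4 | [3,5-bis(benzyloxy)phenyl]magnesium bromide | Br[Mg]c1cc(OCc2ccccc2)cc(OCc2ccccc2)c1 | intermediate
5 | 5-(benzyloxy)-2-{[3,5-bis(benzyloxy)phenyl](hydroxy)methyl}-3-bromophenol, racemic | OC(c1cc(OCc2ccccc2)cc(OCc2ccccc2)c1)c1c(Br)cc(OCc2ccccc2)cc1O | intermediate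
6 | 5-(benzyloxy)-2-{[3,5-bis(benzyloxy)phenyl](4-methylbenzenesulfonyl)methyl}-3-bromophenol, racemic | Cc1ccc(cc1)S(=O)(=O)C(c1cc(OCc2ccccc2)cc(OCc2ccccc2)c1)c1c(Br)cc(OCc2ccccc2)cc1O | intermediate
7 | (1S,4S,5S)-4,7,7-trimethyl-6-thiabicyclo[3.2.1]octane (isothiocineole; also one step from (S)-limonene, sulfur and γ-terpinene) | CC1(C)S[C@H]2C[C@@H]1CC[C@@H]2C | starting material
8 | 4-(benzyloxy)benzyl bromide | BrCc1ccc(OCc2ccccc2)cc1 | starting material
9 | (1S,4S,5S)-6-[4-(benzyloxy)benzyl]-4,7,7-trimethyl-6-thiabicyclo[3.2.1]octan-6-ium tetrafluoroborate, benzyl group on the less hindered sulfur lone pair (sulfur descriptor left open in the SMILES) | CC1(C)[S+](Cc3ccc(OCc4ccccc4)cc3)[C@H]2C[C@@H]1CC[C@@H]2C.F[B-](F)(F)F | intermediate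
10 | 3-(benzyloxy)-6-[3,5-bis(benzyloxy)benzylidene]-5-bromocyclohexa-2,4-dien-1-one, aryl group on the carbonyl side | O=C1C=C(OCc2ccccc2)C=C(Br)/C1=C/c1cc(OCc2ccccc2)cc(OCc2ccccc2)c1 | intermediate
11 | sulfonium ylide formed from 9 by loss of the benzylic proton | CC1(C)[S+]([CH-]c3ccc(OCc4ccccc4)cc3)[C@H]2C[C@@H]1CC[C@@H]2C | intermediate
12 | (2R,3R)-6-(benzyloxy)-3-[3,5-bis(benzyloxy)phenyl]-2-[4-(benzyloxy)phenyl]-4-bromo-2,3-dihydro-1-benzofuran (trans) | Brc1cc(OCc2ccccc2)cc2c1[C@@H](c1cc(OCc3ccccc3)cc(OCc3ccccc3)c1)[C@H](c1ccc(OCc3ccccc3)cc1)O2 | intermediate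
13 | 5,7-dihydroxycoumarin | O=c1ccc2c(O)cc(O)cc2o1 | starting material
14 | 5,7-bis(benzyloxy)coumarin | O=c1ccc2c(OCc3ccccc3)cc(OCc3ccccc3)cc2o1 | intermediate
15 | 4-(benzyloxy)phenylboronic acid | OB(O)c1ccc(OCc2ccccc2)cc1 | starting material
16 | (4S)-5,7-bis(benzyloxy)-4-[4-(benzyloxy)phenyl]-3,4-dihydro-2H-chromen-2-one | O=C1C[C@@H](c2ccc(OCc3ccccc3)cc2)c2c(OCc3ccccc3)cc(OCc3ccccc3)cc2O1 | intermediate
17 | lithium enolate of 16 | [Li]OC1=C[C@@H](c2ccc(OCc3ccccc3)cc2)c2c(OCc3ccccc3)cc(OCc3ccccc3)cc2O1 | intermediate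
18 | chlorozinc enolate of 16 | Cl[Zn]OC1=C[C@@H](c2ccc(OCc3ccccc3)cc2)c2c(OCc3ccccc3)cc(OCc3ccccc3)cc2O1 | intermediate
19 | (3S,4S)-5,7-bis(benzyloxy)-4-[4-(benzyloxy)phenyl]-3-DHBF-3,4-dihydro-2H-chromen-2-one (trans) | O=C1[C@H](c2cc(OCc3ccccc3)cc3c2[C@@H](c2cc(OCc4ccccc4)cc(OCc4ccccc4)c2)[C@H](c2ccc(OCc4ccccc4)cc2)O3)[C@@H](c2ccc(OCc3ccccc3)cc2)c2c(OCc3ccccc3)cc(OCc3ccccc3)cc2O1 | intermediate
20 | (3S,4S)-5,7-bis(benzyloxy)-4-[4-(benzyloxy)phenyl]-3-DHBF-3,4-dihydro-2H-chromen-2-ol, anomer mixture | OC1[C@H](c2cc(OCc3ccccc3)cc3c2[C@@H](c2cc(OCc4ccccc4)cc(OCc4ccccc4)c2)[C@H](c2ccc(OCc4ccccc4)cc2)O3)[C@@H](c2ccc(OCc3ccccc3)cc2)c2c(OCc3ccccc3)cc(OCc3ccccc3)cc2O1 | intermediate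
21 | bis(4,4,5,5-tetramethyl-1,3,2-dioxaborolan-2-yl)methane | C(B1OC(C)(C)C(C)(C)O1)B1OC(C)(C)C(C)(C)O1 | starting material
22 | lithio-bis(4,4,5,5-tetramethyl-1,3,2-dioxaborolan-2-yl)methane | [Li]C(B1OC(C)(C)C(C)(C)O1)B1OC(C)(C)C(C)(C)O1 | intermediate
23 | lithium 3,5-bis(benzyloxy)-2-{(1S,2S)-1-[4-(benzyloxy)phenyl]-2-DHBF-3-oxopropyl}phenolate | O=C[C@H](c2cc(OCc3ccccc3)cc3c2[C@@H](c2cc(OCc4ccccc4)cc(OCc4ccccc4)c2)[C@H](c2ccc(OCc4ccccc4)cc2)O3)[C@@H](c2ccc(OCc3ccccc3)cc2)c2c(OCc3ccccc3)cc(OCc3ccccc3)cc2O[Li] | intermediate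
24 | 3,5-bis(benzyloxy)-2-{(1S,2S,3E)-1-[4-(benzyloxy)phenyl]-2-DHBF-4-Bpin-but-3-en-1-yl}phenol | C(c1ccccc1)Oc1ccc([C@@H](c2c(OCc3ccccc3)cc(OCc3ccccc3)cc2O)[C@H](/C=C/B2OC(C)(C)C(C)(C)O2)c2cc(OCc3ccccc3)cc3c2[C@@H](c2cc(OCc4ccccc4)cc(OCc4ccccc4)c2)[C@H](c2ccc(OCc4ccccc4)cc2)O3)cc1 | intermediate
25 | 3,5-bis(benzyloxy)-2-{(1S,2S,3E)-1-[4-(benzyloxy)phenyl]-2-DHBF-4-Bpin-but-3-en-1-yl}phenyl trifluoromethanesulfonate (precursor of the key step) | C(c1ccccc1)Oc1ccc([C@@H](c2c(OCc3ccccc3)cc(OCc3ccccc3)cc2OS(=O)(=O)C(F)(F)F)[C@H](/C=C/B2OC(C)(C)C(C)(C)O2)c2cc(OCc3ccccc3)cc3c2[C@@H](c2cc(OCc4ccccc4)cc(OCc4ccccc4)c2)[C@H](c2ccc(OCc4ccccc4)cc2)O3)cc1 | intermediate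
26 | [4-(benzyloxy)phenyl]magnesium bromide (THF solution) | Br[Mg]c1ccc(OCc2ccccc2)cc1 | starting material
27 | bromomagnesium ate complex of 25, boron carrying the alkenyl group, the pinacolate and the 4-(benzyloxy)phenyl group | C(c1ccccc1)Oc1ccc([C@@H](c2c(OCc3ccccc3)cc(OCc3ccccc3)cc2OS(=O)(=O)C(F)(F)F)[C@H](/C=C/[B-]2(c3ccc(OCc4ccccc4)cc3)OC(C)(C)C(C)(C)O2)c2cc(OCc3ccccc3)cc3c2[C@@H](c2cc(OCc4ccccc4)cc(OCc4ccccc4)c2)[C@H](c2ccc(OCc4ccccc4)cc2)O3)cc1.[Mg+]Br | intermediate
28 | 5,7-bis(benzyloxy)-1-[4-(benzyloxy)phenyl]-3-{(S)-[4-(benzyloxy)phenyl](Bpin)methyl}-2-DHBF-indane, all-trans, C1 S, C2 S, C3 S (product of the key step) | C(c1ccccc1)Oc1ccc([C@H]2c3c(OCc4ccccc4)cc(OCc4ccccc4)cc3[C@@H]([C@H](B3OC(C)(C)C(C)(C)O3)c3ccc(OCc4ccccc4)cc3)[C@@H]2c2cc(OCc4ccccc4)cc3c2[C@@H](c2cc(OCc4ccccc4)cc(OCc4ccccc4)c2)[C@H](c2ccc(OCc4ccccc4)cc2)O3)cc1 | intermediate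
29 | (S)-[4-(benzyloxy)phenyl]{(1S,2R,3S)-5,7-bis(benzyloxy)-1-[4-(benzyloxy)phenyl]-2-DHBF-indan-3-yl}methanol (C1 is the ring A carbon) | C(c1ccccc1)Oc1ccc([C@H]2c3c(OCc4ccccc4)cc(OCc4ccccc4)cc3[C@@H]([C@H](O)c3ccc(OCc4ccccc4)cc3)[C@@H]2c2cc(OCc4ccccc4)cc3c2[C@@H](c2cc(OCc4ccccc4)cc(OCc4ccccc4)c2)[C@H](c2ccc(OCc4ccccc4)cc2)O3)cc1 | intermediate
30 | CNP0175860.1, (1S,2R,3S)-1-(4-hydroxyphenyl)-3-[(S)-hydroxy(4-hydroxyphenyl)methyl]-2-[(2R,3R)-3-(3,5-dihydroxyphenyl)-6-hydroxy-2-(4-hydroxyphenyl)-2,3-dihydro-1-benzofuran-4-yl]indane-5,7-diol | Oc1ccc([C@H]2c3c(O)cc(O)cc3[C@@H]([C@H](O)c3ccc(O)cc3)[C@@H]2c2cc(O)cc3c2[C@@H](c2cc(O)cc(O)c2)[C@H](c2ccc(O)cc2)O3)cc1 | target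

Total step count: 15. Longest linear sequence: 12 steps (steps 1, 2, 3, 4, 6, 9, 10, 11, 12, 13, 14, 15; from 1 through 2, 3, 5, 6, 12, 19, 20, 24, 25, 28, 29 to 30).

Steps most likely to fail

Step 13 (ring-closing conjunctive coupling). Three things may go wrong. The aryl group may pass from boron to palladium before the metallate shift, which ends in a Suzuki-type biaryl. The arylpalladium may insert the alkene in Heck fashion and lose a β-hydride. Palladium may also bind the alkene face that puts the C3/C8 pair cis to the C2 aryl group. The fallback uses known chemistry only, sets out from 25 and comes back at 29. Perborate oxidation of the alkenyl boronate of 25 gives the β-branched aldehyde F1, in which C3 is a methylene group and C8 the formyl carbon. Addition of 26 at −78 °C gives the epimeric secondary alcohols F2, and Dess–Martin oxidation gives the aryl ketone F3. Palladium-catalysed intramolecular α-arylation of this ketone by the ring F triflate (Pd(OAc)2, a biaryl dialkylphosphine, Cs2CO3, toluene, 80 °C) forms C3–C3a, and the enolisable C3 centre settles in the all-trans aroyl indane F4. Corey–Bakshi–Shibata reduction with the (R)-methyl oxazaborolidine and BH3·SMe2, with the aryl group as the large substituent, then gives the 8S carbinol 29.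

Step 6 ([4+1] annulation). Facial control at the ylide carbon or the anti selectivity of the conjugate addition may be poor, which lowers the enantiomeric and trans purity. The phenoxide may also be benzylated on oxygen by the sulfonium salt before sulfinate is lost. The fallback sets out from 3 (with 8 and Grignard reagent 4) and comes back at 12. Williamson etherification of 3 with 8 gives the aryl ether F5, addition of 4 gives the benzhydrol F6, and MnO2 oxidation gives the benzophenone F7. Condensation with hydrazine gives the hydrazone F8, and MnO2 oxidises it to the diaryl diazo compound F9. The antipode of dirhodium tetrakis[(1-adamantyl)(phthalimido)acetate], Rh2(PTAD)4, that gives the 3R centre then catalyses intramolecular carbene insertion into the benzylic O–CH2 bond and gives the cis-dihydrobenzofuran F10. Trifluoroacetic acid in CH2Cl2 opens and recloses the ring through the 4-benzyloxybenzyl cation, which epimerises C2 only and gives trans 12.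

Step 9 (lactone α-arylation). Transmetalation of the crowded zinc enolate to the ortho-substituted arylpalladium may be too slow, so that 12 is reduced to the arene, or equilibration to the trans lactone may stay incomplete. The fallback reverses the polarity of the two partners, sets out from 16 and 12 and comes back at 19. Bromination of enolate 17 with N-bromosuccinimide gives the α-bromo lactone F11. Magnesium insertion into 12 in the presence of ZnCl2 and LiCl gives the arylzinc chloride F12. Nickel-catalysed Negishi coupling of the secondary α-bromo ester with F12 (NiCl2·glyme, a pyridine-bis(oxazoline) ligand, THF, 0 °C) runs through an α-carbonyl radical and needs no crowded enolate, and the same DBU equilibration then gives 19.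

Further compounds
F1 | step 13 | 3,5-bis(benzyloxy)-2-{(1S,2S)-1-[4-(benzyloxy)phenyl]-2-DHBF-4-oxobutyl}phenyl trifluoromethanesulfonate | C(c1ccccc1)Oc1ccc([C@@H](c2c(OCc3ccccc3)cc(OCc3ccccc3)cc2OS(=O)(=O)C(F)(F)F)[C@H](CC=O)c2cc(OCc3ccccc3)cc3c2[C@@H](c2cc(OCc4ccccc4)cc(OCc4ccccc4)c2)[C@H](c2ccc(OCc4ccccc4)cc2)O3)cc1
F2 | step 13 | 3,5-bis(benzyloxy)-2-{(1S,2S)-1,4-bis[4-(benzyloxy)phenyl]-2-DHBF-4-hydroxybutyl}phenyl trifluoromethanesulfonate, epimers at the carbinol | C(c1ccccc1)Oc1ccc([C@@H](c2c(OCc3ccccc3)cc(OCc3ccccc3)cc2OS(=O)(=O)C(F)(F)F)[C@H](CC(O)c2ccc(OCc3ccccc3)cc2)c2cc(OCc3ccccc3)cc3c2[C@@H](c2cc(OCc4ccccc4)cc(OCc4ccccc4)c2)[C@H](c2ccc(OCc4ccccc4)cc2)O3)cc1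
F3 | step 13 | 3,5-bis(benzyloxy)-2-{(1S,2S)-1,4-bis[4-(benzyloxy)phenyl]-2-DHBF-4-oxobutyl}phenyl trifluoromethanesulfonate | C(c1ccccc1)Oc1ccc([C@@H](c2c(OCc3ccccc3)cc(OCc3ccccc3)cc2OS(=O)(=O)C(F)(F)F)[C@H](CC(=O)c2ccc(OCc3ccccc3)cc2)c2cc(OCc3ccccc3)cc3c2[C@@H](c2cc(OCc4ccccc4)cc(OCc4ccccc4)c2)[C@H](c2ccc(OCc4ccccc4)cc2)O3)cc1
F4 | step 13 | [4-(benzyloxy)phenyl]{5,7-bis(benzyloxy)-1-[4-(benzyloxy)phenyl]-2-DHBF-indan-3-yl}methanone, all-trans | C(c1ccccc1)Oc1ccc([C@H]2c3c(OCc4ccccc4)cc(OCc4ccccc4)cc3[C@@H](C(=O)c3ccc(OCc4ccccc4)cc3)[C@@H]2c2cc(OCc4ccccc4)cc3c2[C@@H](c2cc(OCc4ccccc4)cc(OCc4ccccc4)c2)[C@H](c2ccc(OCc4ccccc4)cc2)O3)cc1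
F5 | step 6 | 4-(benzyloxy)-2-{[4-(benzyloxy)benzyl]oxy}-6-bromobenzaldehyde | O=Cc1c(Br)cc(OCc2ccccc2)cc1OCc1ccc(OCc2ccccc2)cc1
F6 | step 6 | (4-(benzyloxy)-2-{[4-(benzyloxy)benzyl]oxy}-6-bromophenyl)[3,5-bis(benzyloxy)phenyl]methanol, racemic | OC(c1cc(OCc2ccccc2)cc(OCc2ccccc2)c1)c1c(Br)cc(OCc2ccccc2)cc1OCc1ccc(OCc2ccccc2)cc1
F7 | step 6 | (4-(benzyloxy)-2-{[4-(benzyloxy)benzyl]oxy}-6-bromophenyl)[3,5-bis(benzyloxy)phenyl]methanone | O=C(c1cc(OCc2ccccc2)cc(OCc2ccccc2)c1)c1c(Br)cc(OCc2ccccc2)cc1OCc1ccc(OCc2ccccc2)cc1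
F8 | step 6 | hydrazone of F7 | NN=C(c1cc(OCc2ccccc2)cc(OCc2ccccc2)c1)c1c(Br)cc(OCc2ccccc2)cc1OCc1ccc(OCc2ccccc2)cc1
F9 | step 6 | diaryl diazomethane from F8 | [N-]=[N+]=C(c1cc(OCc2ccccc2)cc(OCc2ccccc2)c1)c1c(Br)cc(OCc2ccccc2)cc1OCc1ccc(OCc2ccccc2)cc1
F10 | step 6 | (2S,3R)-6-(benzyloxy)-3-[3,5-bis(benzyloxy)phenyl]-2-[4-(benzyloxy)phenyl]-4-bromo-2,3-dihydro-1-benzofuran (cis) | Brc1cc(OCc2ccccc2)cc2c1[C@@H](c1cc(OCc3ccccc3)cc(OCc3ccccc3)c1)[C@@H](c1ccc(OCc3ccccc3)cc1)O2
F11 | step 9 | 5,7-bis(benzyloxy)-4-[4-(benzyloxy)phenyl]-3-bromo-3,4-dihydro-2H-chromen-2-one, C4 as in 16, epimers at C3 | O=C1C(Br)[C@@H](c2ccc(OCc3ccccc3)cc2)c2c(OCc3ccccc3)cc(OCc3ccccc3)cc2O1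
F12 | step 9 | DHBF-zinc chloride | Cl[Zn]c1cc(OCc2ccccc2)cc2c1[C@@H](c1cc(OCc3ccccc3)cc(OCc3ccccc3)c1)[C@H](c1ccc(OCc3ccccc3)cc1)O2
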